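## Structural features

Caraganin B is an isoflavone: a chromen-4-one (ring A fused to the pyranone ring C) that carries ring B on C3. Ring A is a phloroglucinol unit with a free 5-OH, hydrogen-bonded to the C4 carbonyl, and a 7-OMe. Ring B is a resorcinol with free hydroxyls at C2' and C4' and, at C5', a 1,3-diarylallyl group. The only stereocentre is the methine of that group, (R)-configured, doubly benzylic and allylic, flanked by ring B, a 4-hydroxyphenyl ring and an (E)-styrene that ends in a 2,4-dimethoxyphenyl ring; no other stereocentre stands next to it. The fragile parts are the electron-rich styrene and the methine C–H (acid ionises the chain and lets the ortho 4'-OH close to a flavan; strong base can move the double bond into conjugation and erase the stereocentre) and the pyranone, whose C2 is an acceptor for hydroxide, hydride and carbanions. The real difficulty is the order of events: three methyl ethers must stay while four phenols end up free, so the Lewis-acid chemistry that builds ring C and frees the 5-OH has to be finished before the styrene and the stereocentre exist. The stereocentre must then be set catalytically on a hindered, electron-rich arene beside the pyranone. The key step uses the 1,3,5-oxygenation of ring A: in a 3,5-dimethoxyphenyl ester the two carbons ortho to the ester oxygen (either can become C4a) are equivalent, so acyl migration from the future O1 to C4a forms C4–C4a without a regiochemical choice, and the freed O1 closes ring C at C2.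

## Logic of the disconnections

**22 to 21.** The three phenolic O–Si bonds are cut last. The 4'-oxygen sits ortho to the allylic chain and would capture any cation formed there, so it and the two other exposed phenols stay silylated through all side-chain chemistry. Nothing is gained in skeleton, but every step on the chain becomes chemoselective. The forward cleavage must be close to neutral (buffered fluoride), because 22 tolerates neither strong acid nor strong base.

**21 to 19 through 20.** The side-chain C=C of 21 is traced to the C=O of 19 by way of the carbinol 20. With a ketone β to the stereocentre, the methine becomes the β-carbon of an enone. The forward steps need a hydride source that prefers the aryl ketone to the pyranone carbonyl, and a non-acidic dehydration, which can only run toward the CH2 group and should give the conjugated E alkene.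

**19 to 17 and 18.** The bond between the methine carbon and the 4-oxygenated phenyl ring is cut. This removes the stereocentre and leaves a planar enone and an arylboron reagent. The forward conjugate arylation must select one face of the enone and must leave the α-arylated enone of ring C untouched.

**17 to 13 and 16; 16 to 14.** The enone C=C of 17 is cut into an aryl aldehyde and a stabilised phosphorus ylide; 16 comes from 14 by way of 15. A neutral olefination is required because hydroxide-mediated aldol conditions would open ring C and strip the silyl ethers.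

**13 to 11 through 12.** The two O–Si bonds of 13 are exchanged for the O–isopropyl bonds of 11, and the 5-OH is traced to the 5-O-methyl ether. Alkyl ethers are needed while Lewis acid builds ring C, silyl ethers are needed for the mild end game. The forward dealkylation must cleave the chelated 5-OMe and both secondary ethers but not the 7-OMe, and the silylation must pass over the chelated 5-OH.

**11 to 10.** The C5'–CHO bond is cut back to C5'–Br. A bromide is inert to base, to carbodiimide and to BF3, whereas a free aldehyde would alkylate the electron-rich phenol ring under Lewis acid. The forward formylation must work without organolithium reagents, which ring C would not survive.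

**10 to 8 through 9 (key).** C4–C4a and O1–C2 are cut. Ring C disappears, and the target reduces to an aryl ester of a β-methoxyacrylic acid. The forward step must move the acyl group to an ortho carbon (not the para carbon, and not with attack of the arene on the β-carbon) and then close O1 onto C2 with loss of methanol.

**8 to 6 and 7.** The acyl–oxygen bond of the ester is cut, which gives a symmetrical phenol and an acid. The coupling must be free of acid and strong base to spare the enol ether.

**6 to 3 through 5.** The enol ether carbon (the future C2) is removed from the α-carbon of an arylacetate, together with the enol O–Me bond and the ester exchange. The forward formylation relies on the acidity of the benzylic ester position, and the alkylation must occur on oxygen.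

**3 to 1 through 2.** The C5–Br bond and the two O–isopropyl bonds are cut. Etherification first makes bromination selective for the one unhindered activated position.

## Other disconnections considered

**Alternative 1:** The cut removes ring A: C8–C8a, C7–C8, C5–C6 and C4a–C5 are disconnected, so that the tris-silyl ether A1 comes from the fully elaborated pyranonyl diazoketone A2 and methoxyacetylene A3.
- **Forward key step.** A Danheiser benzannulation in its diazoketone form: long-wavelength irradiation, Wolff shift of the pyranone carbon to the diazo carbon, ketene–alkyne [2+2] cycloaddition, four-electron ring opening, six-electron ring closure and tautomerisation to the phenol.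
- **In its favour.** Ring A and four C–C bonds form in one neutral operation. The polarity of A3 places 7-OMe against 5-OH without a protecting group, and the 5-OH is formed free, so steps 8 and 9 of the chosen route have no counterpart. On regiocontrol of the ring A oxygens, protecting-group economy and bonds formed per step this plan is better.
- **Against it here.** The photochemical step comes last, on a substrate whose electron-rich styrene can isomerise or add to the ketene. The vinyl unit of the ketene belongs to an electron-poor vinylogous ester, a substrate class on which this annulation is not established. A3 is volatile and unstable, and A2 needs diazo chemistry on the most valuable intermediate; both conflict with the aim of a safe route.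
- **Comparison.** Structurally A1 differs from 21 only in one silyl group. Both plans rely on a cascade, but the chosen plan runs its uncertain cascade at step 6 on an achiral bromide, whereas here the risk is taken after the stereocentre is set. Step count is judged about equal, because the 3-aryl-4-pyranone acid behind A2 needs several steps itself.

**Alternative 2:** The cut is C3–C1' together with O1–C2: the isoflavone aldehyde A4 is traced to the 2'-hydroxychalcone A5, in which ring B sits on the β-carbon.
- **Forward key step.** Tl(NO3)3 in methanol with trimethyl orthoformate induces an oxidative 1,2-shift of ring B from the β- to the α-carbon with release of monovalent thallium, giving the keto acetal A6. Acid then joins the 2'-oxygen to the acetal carbon and eliminates methanol.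
- **In its favour.** The sequence is biomimetic, A5 is one aldol condensation away from simple aromatic carbonyl compounds, and the rearrangement of chalcones with an electron-rich migrating ring is established chemistry. On precedent this plan is better than the chosen key step, which needs a new combination. The C5 oxygen is carried as a removable acetal-type ether and the formyl group is present from the start, so neither BCl3 nor the palladium formylation is needed; up to the aldehyde stage the step count is equal or slightly better.
- **Against it here.** A stoichiometric trivalent thallium salt is acutely and cumulatively toxic. The aldehyde partner is a symmetrical dialdehyde that must be condensed once only. The acidic ring closure threatens the acetal-type ethers. Three such ethers must finally be removed from a product that contains the acid-sensitive styrene, which is harsher than fluoride cleavage of aryl silyl ethers.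
- **Comparison.** Structurally A4 is the counterpart of 13 with different protecting groups, and the same end game would follow. The chosen plan replaces the thallium oxidation by a redox-neutral acyl shift and accepts one extra dealkylation step. Overall step count is about equal; the chosen plan is preferred on safety and on the mildness of the final deprotection.

**Alternative 3:** The cut is O1–C8a and C4–C4a, with O1–C2 closing afterwards: the tris-allyl 5-O-methyl ether A7 is traced to the side-chain-bearing β-methoxyacrylic acid A8 and the aryne precursor A9.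
- **Forward key step.** CsF converts A9 into 3,5-dimethoxybenzyne A10. The carboxylate oxygen adds to the aryne carbon remote from the flanking methoxy group, the aryl anion takes the acyl group intramolecularly (net insertion into the C–O bond), and the phenoxide displaces methoxide at C2.
- **In its favour.** The conditions are fluoride and mild base, with no Lewis acid, so the step can be run late with the styrene and stereocentre in place. Regiochemistry is set by the methoxy group next to the aryne bond. Aryne insertion into carboxylic acid C–O bonds is a known reaction type, and attack of the arene on the β-carbon, the main worry of the chosen key step, cannot occur. On mildness and on that selectivity issue this plan is equal or better.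
- **Against it here.** Simple O-arylation without acyl transfer competes. A7 still carries the 5-O-methyl group, whose removal requires a chelating Lewis acid in the presence of the styrene, the allyl ethers and the ionisable methine; this is exactly what the chosen route avoids by dealkylating at step 8. A9 takes several steps involving an organolithium reagent and triflic anhydride. A8 must carry the stereocentre through enolate formylation and saponification.
- **Comparison.** Both plans form the same ring C bonds from the same acrylate carbon skeleton. The chosen plan uses acid early on an achiral substrate; this plan uses fluoride late and pays with a late demethylation. Step count is similar, and final removal of allyl groups with zerovalent palladium is as mild as desilylation.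

Key step: step 6

**Remarks and assumptions**
- The stereocentre of the target is (R): ring B > 4-hydroxyphenyl > alkenyl > H.
- The name, connectivity and E descriptor of the key-step precursor 8 and the connectivity of its product 10 are self-consistent; no correction is needed. The enol ether geometry is lost in step 6, so a Z contaminant in 5, 6 or 8 is tolerable.
- Compounds 14 and 18 are taken to be purchasable.
- In step 12 the ligand enantiomer follows the usual quadrant model for (E)-acceptors (α-si/β-si attack with the S ligand), which gives the R centre here; the sense would be confirmed on the first run.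

## Steps

Step 1
Reactants: 1 methyl 2-(2,4-dihydroxyphenyl)acetate
Product: 2 methyl 2-(2,4-diisopropoxyphenyl)acetate
Conditions: 2-bromopropane, K2CO3, DMF, 60 °C
Reagents that add atoms: 2-bromopropane, CC(C)Br
Why: Williamson ether synthesis on both phenols; K2CO3 does not deprotonate the benzylic ester carbon, and isopropyl ethers are chosen because BCl3 later removes them while the 7-OMe stays.

Step 2
Reactants: 2 methyl 2-(2,4-diisopropoxyphenyl)acetate
Product: 3 methyl 2-(5-bromo-2,4-diisopropoxyphenyl)acetate
Conditions: NBS, MeCN, 0 °C → rt
Reagents that add atoms: N-bromosuccinimide, O=C1CCC(=O)N1Br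
Why: Electrophilic aromatic bromination; C5 is para to one alkoxy group and ortho to the other, whereas C3 is shielded between two isopropoxy groups, so monobromination at C5 is expected.

Step 3
Reactants: 3 methyl 2-(5-bromo-2,4-diisopropoxyphenyl)acetate
Product: 5 methyl (E)-2-(5-bromo-2,4-diisopropoxyphenyl)-3-methoxyacrylate, via sodium enolate of the formyl ester 4 (not isolated)
Conditions: NaOMe, HCO2Me, THF, 0 °C → rt; then MeOTs, DMF, rt
Reagents that add atoms: methyl formate, COC=O; methyl p-toluenesulfonate, COS(=O)(=O)c1ccc(C)cc1
Why: Crossed Claisen condensation (formylation) driven by formation of the stabilised enolate, then O-alkylation by the hard sulfonate; C-methylation would create a quaternary centre, and the E enol ether is the usual thermodynamic product.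

Step 4
Reactants: 5 methyl (E)-2-(5-bromo-2,4-diisopropoxyphenyl)-3-methoxyacrylate
Product: 6 (E)-2-(5-bromo-2,4-diisopropoxyphenyl)-3-methoxyacrylic acid
Conditions: LiOH·H2O, THF/MeOH/H2O, 45 °C; then 1 M HCl to pH 4, 0 °C
Reagents that add atoms: lithium hydroxide, [Li+].[OH-]
Why: Saponification by acyl–oxygen cleavage; the β-methoxyacrylate is a vinylogous carbonate that resists hydroxide at this temperature, and brief cold acidification spares the enol ether.

Step 5
Reactants: 6 (E)-2-(5-bromo-2,4-diisopropoxyphenyl)-3-methoxyacrylic acid, 7 3,5-dimethoxyphenol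
Product: 8 3,5-dimethoxyphenyl (E)-2-(5-bromo-2,4-diisopropoxyphenyl)-3-methoxyacrylate
Conditions: EDC·HCl, 4-(dimethylamino)pyridine (0.2 equiv), CH2Cl2, 0 °C → rt
Reagents that add atoms: none
Why: Steglich esterification; the pyridine catalyst carries the acyl group from the O-acylisourea to the phenol, and neither acid nor strong base touches the enol ether.

Step 6
Reactants: 8 3,5-dimethoxyphenyl (E)-2-(5-bromo-2,4-diisopropoxyphenyl)-3-methoxyacrylate
Product: 10 3-(5-bromo-2,4-diisopropoxyphenyl)-5,7-dimethoxy-4H-chromen-4-one, via ortho-hydroxyaryl methoxyvinyl ketone 9 (not isolated)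
Conditions: BF3·OEt2 (3 equiv, promoter), PhCl, 80 °C; then MeOH, 50 °C
Reagents that add atoms: none
Why: Proposed new method: BF3 binds the ester oxygens and ionises the acyl–oxygen bond to a boron-complexed 3,5-dimethoxyphenoxide and an acylium ion stabilised as a vinylogous oxocarbenium ion by the β-methoxy group; recombination at a carbon ortho to the phenol oxygen forms C4–C4a and gives the chelated ketone 9. The closest known reaction type is the Lewis-acid Fries rearrangement of 3,5-dimethoxyphenyl esters to 2-hydroxy-4,6-dimethoxyaryl ketones, and the second stage mirrors the acid-induced closure of ortho-hydroxyaryl β-aminovinyl ketones to chromones; joining the two on a β-methoxyacrylate ester is the new element. Ring C closes by a 6-endo-trig addition of the phenol oxygen to the β-carbon of the boron-activated enone followed by loss of methanol (addition–elimination), which forms O1–C2 and makes the sequence irreversible. No stereocentre is created, and the enol ether geometry disappears. Two selectivities are needed: ortho over para migration, secured because the two ortho carbons are equivalent, the para carbon is flanked by two methoxy groups, and only the ortho ketone is chelated by boron and drained by cyclisation; and acyl migration over attack of the ester's own aryl ring on the activated β-carbon (Pechmann-type closure to a 3-arylcoumarin), which should be disfavoured because it needs the less stable s-cis ester conformer and a β-carbon crowded by the α-aryl group, while ionisation is helped by the stabilised acylium ion. The isopropyl ethers and the bromide should be inert to BF3·OEt2 at this temperature, and stray loss of the 5-O-methyl group would be harmless because step 8 removes it anyway. The methanol finish breaks the boron chelate and completes any unfinished ring closure.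

Step 7
Reactants: 10 3-(5-bromo-2,4-diisopropoxyphenyl)-5,7-dimethoxy-4H-chromen-4-one
Product: 11 5-(5,7-dimethoxy-4-oxo-4H-chromen-3-yl)-2,4-diisopropoxybenzaldehyde
Conditions: Pd(OAc)2 (3 mol %), 1,4-bis(diphenylphosphino)butane (4.5 mol %), N-formylsaccharin, Et3SiH, Na2CO3, DMF, 80 °C
Reagents that add atoms: N-formylsaccharin, O=CN1C(=O)c2ccccc2S1(=O)=O
Why: Palladium-catalysed reductive carbonylation of an aryl bromide (oxidative addition, CO insertion, hydride transfer from the silane to the acylpalladium species); CO is released in the flask from a crystalline surrogate, so neither a CO cylinder nor an organolithium reagent, which ring C would not tolerate, is needed.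

Step 8
Reactants: 11 5-(5,7-dimethoxy-4-oxo-4H-chromen-3-yl)-2,4-diisopropoxybenzaldehyde
Product: 12 2,4-dihydroxy-5-(5-hydroxy-7-methoxy-4-oxo-4H-chromen-3-yl)benzaldehyde
Conditions: BCl3 (6 equiv), CH2Cl2, −78 → 0 °C; then H2O
Reagents that add atoms: none
Why: Lewis-acid ether cleavage; the secondary isopropyl ethers ionise readily once boron is bound, and the 5-OMe is cleaved because BCl3 chelates between its oxygen and the C4 carbonyl, whereas the unchelated 7-OMe should survive at or below 0 °C.

Step 9
Reactants: 12 2,4-dihydroxy-5-(5-hydroxy-7-methoxy-4-oxo-4H-chromen-3-yl)benzaldehyde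
Product: 13 5-(5-hydroxy-7-methoxy-4-oxo-4H-chromen-3-yl)-2,4-bis(triisopropylsilyloxy)benzaldehyde
Conditions: TIPSCl (2.4 equiv), imidazole, DMF, rt
Reagents that add atoms: chlorotriisopropylsilane, CC(C)[Si](Cl)(C(C)C)C(C)C
Why: Silylation of phenols; the 5-OH is locked in a strong hydrogen bond to the C4 carbonyl and is far less nucleophilic than the ring B phenols, and the bulky silyl group is chosen because these ethers sit ortho and para to a carbonyl substituent and must resist later aqueous and hydride conditions.

Step 10
Reactants: 14 2-bromo-1-(2,4-dimethoxyphenyl)ethan-1-one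
Product: 16 1-(2,4-dimethoxyphenyl)-2-(triphenyl-λ5-phosphanylidene)ethan-1-one, via phenacylphosphonium bromide 15 (not isolated)
Conditions: PPh3, toluene, rt; then 2 M NaOH (aq), CH2Cl2, rt
Reagents that add atoms: triphenylphosphine, c1ccc(cc1)P(c1ccccc1)c1ccccc1
Why: SN2 quaternisation of the phosphine by the α-bromoketone followed by deprotonation of the acidic phosphonium salt gives the stabilised, storable acyl ylide.

Step 11
Reactants: 13 5-(5-hydroxy-7-methoxy-4-oxo-4H-chromen-3-yl)-2,4-bis(triisopropylsilyloxy)benzaldehyde, 16 1-(2,4-dimethoxyphenyl)-2-(triphenyl-λ5-phosphanylidene)ethan-1-one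
Product: 17 3-{5-[(E)-3-(2,4-dimethoxyphenyl)-3-oxoprop-1-en-1-yl]-2,4-bis(triisopropylsilyloxy)phenyl}-5-hydroxy-7-methoxy-4H-chromen-4-one
Conditions: toluene, 100 °C
Reagents that add atoms: none
Why: Wittig reaction of a stabilised ylide, which should give the E enone under neutral conditions and so avoids the hydroxide of an aldol condensation, which would open ring C and cleave the silyl ethers.

Step 12
Reactants: 17 3-{5-[(E)-3-(2,4-dimethoxyphenyl)-3-oxoprop-1-en-1-yl]-2,4-bis(triisopropylsilyloxy)phenyl}-5-hydroxy-7-methoxy-4H-chromen-4-one, 18 [4-(tert-butyldimethylsilyloxy)phenyl]boronic acid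
Product: 19 3-{5-[(1R)-1-[4-(tert-butyldimethylsilyloxy)phenyl]-3-(2,4-dimethoxyphenyl)-3-oxopropyl]-2,4-bis(triisopropylsilyloxy)phenyl}-5-hydroxy-7-methoxy-4H-chromen-4-one
Conditions: [Rh(OH)((S)-binap)]2 (3 mol %), dioxane/H2O 10:1, 40 °C
Reagents that add atoms: none
Why: Hayashi–Miyaura asymmetric conjugate arylation (transmetalation to the hydroxo-rhodium complex, insertion of the enone into the aryl–rhodium bond, hydrolysis of the rhodium enolate) without added base, which protects the silyl ethers. The new stereocentre is set by the S-configured bisphosphine, which should direct the aryl group to the β-si face of the E enone and so give the R centre. The α-arylated enone of ring C is too hindered and too electron-rich to insert.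

Step 13
Reactants: 19 3-{5-[(1R)-1-[4-(tert-butyldimethylsilyloxy)phenyl]-3-(2,4-dimethoxyphenyl)-3-oxopropyl]-2,4-bis(triisopropylsilyloxy)phenyl}-5-hydroxy-7-methoxy-4H-chromen-4-one
Product: 20 3-{5-[(1R)-1-[4-(tert-butyldimethylsilyloxy)phenyl]-3-(2,4-dimethoxyphenyl)-3-hydroxypropyl]-2,4-bis(triisopropylsilyloxy)phenyl}-5-hydroxy-7-methoxy-4H-chromen-4-one (both carbinol epimers)
Conditions: NaBH4, CeCl3·7H2O, MeOH/THF, −20 → 0 °C
Reagents that add atoms: none
Why: Luche reduction; the cerium-modified borohydride favours 1,2-addition to the ketone over conjugate addition to C2 of ring C, whose carbonyl is a vinylogous ester further deactivated by the 5-OH chelate. The new carbinol centre is not controlled and is removed in step 14.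

Step 14
Reactants: 20 3-{5-[(1R)-1-[4-(tert-butyldimethylsilyloxy)phenyl]-3-(2,4-dimethoxyphenyl)-3-hydroxypropyl]-2,4-bis(triisopropylsilyloxy)phenyl}-5-hydroxy-7-methoxy-4H-chromen-4-one
Product: 21 3-{5-[(1R,2E)-1-[4-(tert-butyldimethylsilyloxy)phenyl]-3-(2,4-dimethoxyphenyl)prop-2-en-1-yl]-2,4-bis(triisopropylsilyloxy)phenyl}-5-hydroxy-7-methoxy-4H-chromen-4-one
Conditions: Burgess reagent (methyl N-(triethylammoniosulfonyl)carbamate), THF, 50 °C
Reagents that add atoms: none
Why: Burgess dehydration (syn-elimination of the O-sulfamate) under neutral conditions; only the CH2 group offers β-hydrogens, so the double bond can form only in conjugation with the dimethoxyphenyl ring, E by preference, and the methine C–H is not involved, so the stereocentre is untouched.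

Step 15
Reactants: 21 3-{5-[(1R,2E)-1-[4-(tert-butyldimethylsilyloxy)phenyl]-3-(2,4-dimethoxyphenyl)prop-2-en-1-yl]-2,4-bis(triisopropylsilyloxy)phenyl}-5-hydroxy-7-methoxy-4H-chromen-4-one
Product: 22 caraganin B, 3-{2,4-dihydroxy-5-[(1R,2E)-3-(2,4-dimethoxyphenyl)-1-(4-hydroxyphenyl)prop-2-en-1-yl]phenyl}-5-hydroxy-7-methoxy-4H-chromen-4-one
Conditions: Bu4NF, AcOH (1:1), THF, 0 °C → rt
Reagents that add atoms: none
Why: Fluoride-induced cleavage of the three aryl silyl ethers, driven by the Si–F bond; the acetic acid buffer keeps the phenols protonated, so neither ring C nor the allylic methine meets strong base and no acid strong enough to ionise the chain is present.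

## Compound list

1 | methyl 2-(2,4-dihydroxyphenyl)acetate | COC(=O)Cc1ccc(O)cc1O | starting material
2 | methyl 2-(2,4-diisopropoxyphenyl)acetate | COC(=O)Cc1ccc(OC(C)C)cc1OC(C)C | intermediate
3 | methyl 2-(5-bromo-2,4-diisopropoxyphenyl)acetate | COC(=O)Cc1cc(Br)c(OC(C)C)cc1OC(C)C | intermediate
4 | sodium enolate of methyl 2-(5-bromo-2,4-diisopropoxyphenyl)-3-oxopropanoate (not isolated) | [Na+].[O-]C=C(C(=O)OC)c1cc(Br)c(OC(C)C)cc1OC(C)C | intermediate
5 | methyl (E)-2-(5-bromo-2,4-diisopropoxyphenyl)-3-methoxyacrylate | CO/C=C(\c1cc(Br)c(OC(C)C)cc1OC(C)C)C(=O)OC | intermediate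
6 | (E)-2-(5-bromo-2,4-diisopropoxyphenyl)-3-methoxyacrylic acid | CO/C=C(\c1cc(Br)c(OC(C)C)cc1OC(C)C)C(=O)O | intermediate
7 | 3,5-dimethoxyphenol | COc1cc(O)cc(OC)c1 | starting material
8 | 3,5-dimethoxyphenyl (E)-2-(5-bromo-2,4-diisopropoxyphenyl)-3-methoxyacrylate | CO/C=C(\c1cc(Br)c(OC(C)C)cc1OC(C)C)C(=O)Oc1cc(OC)cc(OC)c1 | intermediate
9 | (E)-2-(5-bromo-2,4-diisopropoxyphenyl)-1-(2-hydroxy-4,6-dimethoxyphenyl)-3-methoxyprop-2-en-1-one (boron-chelated in the flask, not isolated) | CO/C=C(\c1cc(Br)c(OC(C)C)cc1OC(C)C)C(=O)c1c(O)cc(OC)cc1OC | intermediate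
10 | 3-(5-bromo-2,4-diisopropoxyphenyl)-5,7-dimethoxy-4H-chromen-4-one | COc1cc(OC)c2c(c1)occ(-c1cc(Br)c(OC(C)C)cc1OC(C)C)c2=O | intermediate
11 | 5-(5,7-dimethoxy-4-oxo-4H-chromen-3-yl)-2,4-diisopropoxybenzaldehyde | COc1cc(OC)c2c(c1)occ(-c1cc(C=O)c(OC(C)C)cc1OC(C)C)c2=O | intermediate
12 | 2,4-dihydroxy-5-(5-hydroxy-7-methoxy-4-oxo-4H-chromen-3-yl)benzaldehyde | COc1cc(O)c2c(c1)occ(-c1cc(C=O)c(O)cc1O)c2=O | intermediate
13 | 5-(5-hydroxy-7-methoxy-4-oxo-4H-chromen-3-yl)-2,4-bis(triisopropylsilyloxy)benzaldehyde | COc1cc(O)c2c(c1)occ(-c1cc(C=O)c(O[Si](C(C)C)(C(C)C)C(C)C)cc1O[Si](C(C)C)(C(C)C)C(C)C)c2=O | intermediate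
14 | 2-bromo-1-(2,4-dimethoxyphenyl)ethan-1-one | COc1ccc(C(=O)CBr)c(OC)c1 | starting material
15 | [2-(2,4-dimethoxyphenyl)-2-oxoethyl]triphenylphosphonium bromide (not isolated) | COc1ccc(C(=O)C[P+](c2ccccc2)(c2ccccc2)c2ccccc2)c(OC)c1.[Br-] | intermediate
16 | 1-(2,4-dimethoxyphenyl)-2-(triphenyl-λ5-phosphanylidene)ethan-1-one | COc1ccc(C(=O)C=P(c2ccccc2)(c2ccccc2)c2ccccc2)c(OC)c1 | intermediate
17 | 3-{5-[(E)-3-(2,4-dimethoxyphenyl)-3-oxoprop-1-en-1-yl]-2,4-bis(triisopropylsilyloxy)phenyl}-5-hydroxy-7-methoxy-4H-chromen-4-one | COc1ccc(C(=O)/C=C/c2cc(-c3coc4cc(OC)cc(O)c4c3=O)c(O[Si](C(C)C)(C(C)C)C(C)C)cc2O[Si](C(C)C)(C(C)C)C(C)C)c(OC)c1 | intermediate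
18 | [4-(tert-butyldimethylsilyloxy)phenyl]boronic acid | CC(C)(C)[Si](C)(C)Oc1ccc(B(O)O)cc1 | starting material
19 | 3-{5-[(1R)-1-[4-(tert-butyldimethylsilyloxy)phenyl]-3-(2,4-dimethoxyphenyl)-3-oxopropyl]-2,4-bis(triisopropylsilyloxy)phenyl}-5-hydroxy-7-methoxy-4H-chromen-4-one | COc1ccc(C(=O)C[C@H](c2ccc(O[Si](C)(C)C(C)(C)C)cc2)c2cc(-c3coc4cc(OC)cc(O)c4c3=O)c(O[Si](C(C)C)(C(C)C)C(C)C)cc2O[Si](C(C)C)(C(C)C)C(C)C)c(OC)c1 | intermediate
20 | 3-{5-[(1R)-1-[4-(tert-butyldimethylsilyloxy)phenyl]-3-(2,4-dimethoxyphenyl)-3-hydroxypropyl]-2,4-bis(triisopropylsilyloxy)phenyl}-5-hydroxy-7-methoxy-4H-chromen-4-one (carbinol centre unassigned, both epimers) | COc1ccc(C(O)C[C@H](c2ccc(O[Si](C)(C)C(C)(C)C)cc2)c2cc(-c3coc4cc(OC)cc(O)c4c3=O)c(O[Si](C(C)C)(C(C)C)C(C)C)cc2O[Si](C(C)C)(C(C)C)C(C)C)c(OC)c1 | intermediate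
21 | 3-{5-[(1R,2E)-1-[4-(tert-butyldimethylsilyloxy)phenyl]-3-(2,4-dimethoxyphenyl)prop-2-en-1-yl]-2,4-bis(triisopropylsilyloxy)phenyl}-5-hydroxy-7-methoxy-4H-chromen-4-one | COc1ccc(/C=C/[C@H](c2ccc(O[Si](C)(C)C(C)(C)C)cc2)c2cc(-c3coc4cc(OC)cc(O)c4c3=O)c(O[Si](C(C)C)(C(C)C)C(C)C)cc2O[Si](C(C)C)(C(C)C)C(C)C)c(OC)c1 | intermediate
22 | caraganin B, 3-{2,4-dihydroxy-5-[(1R,2E)-3-(2,4-dimethoxyphenyl)-1-(4-hydroxyphenyl)prop-2-en-1-yl]phenyl}-5-hydroxy-7-methoxy-4H-chromen-4-one | COc1ccc(/C=C/[C@H](c2ccc(O)cc2)c2cc(-c3coc4cc(OC)cc(O)c4c3=O)c(O)cc2O)c(OC)c1 | target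

## Step count and least certain steps

Total: 15 steps. Longest linear sequence: 14 steps (steps 1–9 and 11–15); step 10 is a one-step side branch.

**Step 6 (key step, proposed new method).** The most likely failure is that the ester's own aryl ring attacks the Lewis-acid-activated β-carbon and closes to a coumarin, because an aryl β-alkoxyacrylate is also a Pechmann-type substrate. Partial loss of isopropyl groups at the temperature needed for ionisation, or some para migration, is the second concern.
Fallback (known chemistry), setting out from 3 and returning at 10: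
- The ester is saponified (LiOH, aqueous THF; dilute HCl) to 2-(5-bromo-2,4-diisopropoxyphenyl)acetic acid F1.
- F1 acylates 7 ortho to the hydroxyl group under BF3·OEt2 at 80 °C (Friedel–Crafts acylation) to give the deoxybenzoin 2-(5-bromo-2,4-diisopropoxyphenyl)-1-(2-hydroxy-4,6-dimethoxyphenyl)ethan-1-one F2.
- Heating F2 with N,N-dimethylformamide dimethyl acetal in toluene supplies the C2 carbon and closes ring C with loss of dimethylamine, giving 10.
- This builds C4–C4a intermolecularly and adds C2 last, so the β-carbon electrophile that causes the problem never exists.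

**Step 12.** Insertion of the enone into the aryl–rhodium bond may be slow, because the β-aryl group is electron-rich and carries an ortho silyloxy group. Protodeboronation of 18 could then outrun the addition, and facial discrimination by the bisphosphine may be eroded for a β-aryl enone.
Fallback, setting out from 13 and returning at 20:
- Wittig reaction of 13 with (triphenylphosphoranylidene)acetaldehyde gives the more electrophilic and less hindered acceptor 3-{5-[(E)-3-oxoprop-1-en-1-yl]-2,4-bis(triisopropylsilyloxy)phenyl}-5-hydroxy-7-methoxy-4H-chromen-4-one F3.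
- Conjugate arylation of F3 with 18 is run with [RhCl(C2H4)2]2 and a chiral bicyclo[2.2.2]octadiene ligand (the enantiomer that serves the β-si face), giving the aldehyde (3R)-3-[4-(tert-butyldimethylsilyloxy)phenyl]-3-[5-(5-hydroxy-7-methoxy-4-oxo-4H-chromen-3-yl)-2,4-bis(triisopropylsilyloxy)phenyl]propanal F4.
- Rhodium-catalysed 1,2-addition of (2,4-dimethoxyphenyl)boronic acid to F4 (Rh(acac)(CO)2, dppf, aqueous DME, 80 °C) delivers 20.
- The stereocentre is set on an enal instead of an enone, and the carbinol arises by aryl addition instead of hydride reduction.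

**Step 13.** Hydride may be delivered to C2 or C4 of ring C in competition with reduction of the ketone, which is deactivated by its ortho and para methoxy groups. Over-reduction of the heterocycle would be hard to reverse.
Fallback, setting out from 13 and returning at 21 (no carbonyl reduction and no dehydration):
- Horner–Wadsworth–Emmons reaction of 13 with diethyl [(pyridin-2-ylsulfonyl)methyl]phosphonate (LiCl, DBU, MeCN) gives the vinyl sulfone 5-hydroxy-7-methoxy-3-{5-[(E)-2-(pyridin-2-ylsulfonyl)ethenyl]-2,4-bis(triisopropylsilyloxy)phenyl}-4H-chromen-4-one F5.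
- Chelation-assisted conjugate arylation of F5 with 18 (Rh(acac)(C2H4)2 with the Chiraphos enantiomer that serves the β-re face, aqueous dioxane) gives the sulfone 3-{5-[(1R)-1-[4-(tert-butyldimethylsilyloxy)phenyl]-2-(pyridin-2-ylsulfonyl)ethyl]-2,4-bis(triisopropylsilyloxy)phenyl}-5-hydroxy-7-methoxy-4H-chromen-4-one F6.
- Julia–Kocienski-type olefination of F6 with 2,4-dimethoxybenzaldehyde (KN(SiMe3)2, one extra equivalent for the 5-OH, DME, −78 °C) forms the styrene directly and gives 21, expected mainly as the E isomer with an aromatic aldehyde.

**Step 14.** The very electron-rich benzylic sulfamate may ionise before the concerted syn-elimination occurs. The cation could then alkylate another arene intermolecularly or be captured by the reagent, and the 5-OH may consume part of the reagent.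
Fallback, setting out from 20 and returning at 21:
- The alcohol is converted with MsCl and Et3N in CH2Cl2 at −20 °C, through its mesylate, into the benzylic chloride 3-{5-[(1R)-1-[4-(tert-butyldimethylsilyloxy)phenyl]-3-chloro-3-(2,4-dimethoxyphenyl)propyl]-2,4-bis(triisopropylsilyloxy)phenyl}-5-hydroxy-7-methoxy-4H-chromen-4-one F7.
- F7 is not purified; DBU in the same flask eliminates hydrogen chloride to give 21.
- This replaces the one-stage intramolecular elimination by substitution followed by base-induced elimination in the presence of excess amine, which intercepts the cation as the alkene.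

**Step 7.** The silane may intercept the arylpalladium bromide before CO insertion (hydrodebromination), because the electron-rich, ortho-alkoxylated position reacts slowly. Conjugate hydrosilylation of ring C is a lesser concern.
Fallback, setting out from 10 and returning at 11:
- Suzuki–Miyaura coupling of 10 with vinylboronic acid pinacol ester (PdCl2(dppf), K2CO3, dioxane/H2O, 80 °C) gives 3-(5-ethenyl-2,4-diisopropoxyphenyl)-5,7-dimethoxy-4H-chromen-4-one F8.
- Lemieux–Johnson cleavage of F8 (K2OsO4·2H2O cat., NaIO4, 2,6-lutidine, dioxane/H2O) gives 11; the electron-poor, trisubstituted C2=C3 bond of ring C should be much slower to dihydroxylate than the styrene.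
- No hydride source is present in either operation.

## Further compounds

F1 | step 6 | 2-(5-bromo-2,4-diisopropoxyphenyl)acetic acid | OC(=O)Cc1cc(Br)c(OC(C)C)cc1OC(C)C
F2 | step 6 | 2-(5-bromo-2,4-diisopropoxyphenyl)-1-(2-hydroxy-4,6-dimethoxyphenyl)ethan-1-one | COc1cc(O)c(C(=O)Cc2cc(Br)c(OC(C)C)cc2OC(C)C)c(OC)c1
F3 | step 12 | 3-{5-[(E)-3-oxoprop-1-en-1-yl]-2,4-bis(triisopropylsilyloxy)phenyl}-5-hydroxy-7-methoxy-4H-chromen-4-one | COc1cc(O)c2c(c1)occ(-c1cc(/C=C/C=O)c(O[Si](C(C)C)(C(C)C)C(C)C)cc1O[Si](C(C)C)(C(C)C)C(C)C)c2=O
F4 | step 12 | (3R)-3-[4-(tert-butyldimethylsilyloxy)phenyl]-3-[5-(5-hydroxy-7-methoxy-4-oxo-4H-chromen-3-yl)-2,4-bis(triisopropylsilyloxy)phenyl]propanal | O=CC[C@H](c1ccc(O[Si](C)(C)C(C)(C)C)cc1)c1cc(-c2coc3cc(OC)cc(O)c3c2=O)c(O[Si](C(C)C)(C(C)C)C(C)C)cc1O[Si](C(C)C)(C(C)C)C(C)C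
F5 | step 13 | 5-hydroxy-7-methoxy-3-{5-[(E)-2-(pyridin-2-ylsulfonyl)ethenyl]-2,4-bis(triisopropylsilyloxy)phenyl}-4H-chromen-4-one | COc1cc(O)c2c(c1)occ(-c1cc(/C=C/S(=O)(=O)c3ccccn3)c(O[Si](C(C)C)(C(C)C)C(C)C)cc1O[Si](C(C)C)(C(C)C)C(C)C)c2=O
F6 | step 13 | 3-{5-[(1R)-1-[4-(tert-butyldimethylsilyloxy)phenyl]-2-(pyridin-2-ylsulfonyl)ethyl]-2,4-bis(triisopropylsilyloxy)phenyl}-5-hydroxy-7-methoxy-4H-chromen-4-one | O=S(=O)(C[C@H](c1ccc(O[Si](C)(C)C(C)(C)C)cc1)c1cc(-c2coc3cc(OC)cc(O)c3c2=O)c(O[Si](C(C)C)(C(C)C)C(C)C)cc1O[Si](C(C)C)(C(C)C)C(C)C)c1ccccn1
F7 | step 14 | 3-{5-[(1R)-1-[4-(tert-butyldimethylsilyloxy)phenyl]-3-chloro-3-(2,4-dimethoxyphenyl)propyl]-2,4-bis(triisopropylsilyloxy)phenyl}-5-hydroxy-7-methoxy-4H-chromen-4-one (chloride-bearing centre unassigned) | COc1ccc(C(Cl)C[C@H](c2ccc(O[Si](C)(C)C(C)(C)C)cc2)c2cc(-c3coc4cc(OC)cc(O)c4c3=O)c(O[Si](C(C)C)(C(C)C)C(C)C)cc2O[Si](C(C)C)(C(C)C)C(C)C)c(OC)c1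
F8 | step 7 | 3-(5-ethenyl-2,4-diisopropoxyphenyl)-5,7-dimethoxy-4H-chromen-4-one | COc1cc(OC)c2c(c1)occ(-c1cc(C=C)c(OC(C)C)cc1OC(C)C)c2=O
A1 | alternative 1 | tris-O-triisopropylsilyl caraganin B | COc1ccc(/C=C/[C@H](c2ccc(O[Si](C(C)C)(C(C)C)C(C)C)cc2)c2cc(-c3coc4cc(OC)cc(O)c4c3=O)c(O[Si](C(C)C)(C(C)C)C(C)C)cc2O[Si](C(C)C)(C(C)C)C(C)C)c(OC)c1
A2 | alternative 1 | 2-(2-diazoacetyl)-5-{5-[(1R,2E)-3-(2,4-dimethoxyphenyl)-1-[4-(triisopropylsilyloxy)phenyl]prop-2-en-1-yl]-2,4-bis(triisopropylsilyloxy)phenyl}-4H-pyran-4-one | COc1ccc(/C=C/[C@H](c2ccc(O[Si](C(C)C)(C(C)C)C(C)C)cc2)c2cc(-c3coc(C(=O)C=[N+]=[N-])cc3=O)c(O[Si](C(C)C)(C(C)C)C(C)C)cc2O[Si](C(C)C)(C(C)C)C(C)C)c(OC)c1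
A3 | alternative 1 | methoxyacetylene | COC#C
A4 | alternative 2 | 3-{5-formyl-2,4-bis[2-(trimethylsilyl)ethoxymethoxy]phenyl}-7-methoxy-5-[2-(trimethylsilyl)ethoxymethoxy]-4H-chromen-4-one | COc1cc(OCOCC[Si](C)(C)C)c2c(c1)occ(-c1cc(C=O)c(OCOCC[Si](C)(C)C)cc1OCOCC[Si](C)(C)C)c2=O
A5 | alternative 2 | (E)-3-{5-formyl-2,4-bis[2-(trimethylsilyl)ethoxymethoxy]phenyl}-1-{2-hydroxy-4-methoxy-6-[2-(trimethylsilyl)ethoxymethoxy]phenyl}prop-2-en-1-one | COc1cc(O)c(C(=O)/C=C/c2cc(C=O)c(OCOCC[Si](C)(C)C)cc2OCOCC[Si](C)(C)C)c(OCOCC[Si](C)(C)C)c1
A6 | alternative 2 | 2-{5-formyl-2,4-bis[2-(trimethylsilyl)ethoxymethoxy]phenyl}-1-{2-hydroxy-4-methoxy-6-[2-(trimethylsilyl)ethoxymethoxy]phenyl}-3,3-dimethoxypropan-1-one (racemic) | COc1cc(O)c(C(=O)C(C(OC)OC)c2cc(C=O)c(OCOCC[Si](C)(C)C)cc2OCOCC[Si](C)(C)C)c(OCOCC[Si](C)(C)C)c1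
A7 | alternative 3 | tris-O-allyl 5-O-methyl caraganin B | COc1ccc(/C=C/[C@H](c2ccc(OCC=C)cc2)c2cc(-c3coc4cc(OC)cc(OC)c4c3=O)c(OCC=C)cc2OCC=C)c(OC)c1
A8 | alternative 3 | (E)-2-{2,4-bis(allyloxy)-5-[(1R,2E)-1-[4-(allyloxy)phenyl]-3-(2,4-dimethoxyphenyl)prop-2-en-1-yl]phenyl}-3-methoxyacrylic acid | COc1ccc(/C=C/[C@H](c2ccc(OCC=C)cc2)c2cc(/C(=C\OC)C(=O)O)c(OCC=C)cc2OCC=C)c(OC)c1
A9 | alternative 3 | 3,5-dimethoxy-2-(trimethylsilyl)phenyl trifluoromethanesulfonate | COc1cc(OC)c([Si](C)(C)C)c(OS(=O)(=O)C(F)(F)F)c1
A10 | alternative 3 | 3,5-dimethoxybenzyne | COC1=CC(OC)=CC#C1
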